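## Analysis of the target

Target 27 is two units joined through the methylene carbon C7. The first is a tetrahydrofuran (O1, C2 bearing ring A, C3 bearing the hydroxymethyl carbon C9, C4 bearing C7, C5). The second is a 2',3'-dihydrobenzofuran (O1', C2' bearing ring C, C3' bearing the hydroxymethyl carbon C9', C3a', C4' with OMe, C5', C6' bonded to C7, C7', C7a'); ring B is its benzo ring. Ring A is 3-hydroxy-4-methoxyphenyl and ring C is 4-hydroxy-3-methoxyphenyl.

There are five stereocentres in two groups. The tetrahydrofuran is 2R,3S,4S, with ring A trans to C9 and C9 cis to C7. The dihydrobenzofuran is 2'S,3'R, with ring C trans to C9'. C7 and ring B insulate the groups from each other, so each needs its own absolute control.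

The sensitive groups are two free phenols, two primary alcohols and two benzylic C–O bonds (C2–O1 para to the OMe of ring A, C2'–O1' para to the OH of ring C). These bonds ionise in acid and cleave on long hydrogenolysis, and the second opens to a quinone methide in hot base.

The hard part is ring B. It is 1,2,3,5-tetrasubstituted, and C3a' lies between two oxygen-bearing carbons (C7a' and C4'), so the C3a'–C3' bond must be made at the most crowded ring position, next to a stereocentre. The 3,4-cis relation on the tetrahydrofuran is also the less stable one.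

The strategy rests on one feature: the array O1'–C2'(ring C)–C3'(C9')–C3a' with OMe on C4' is the ring-contracted isomer of a 5-methoxyflavanone in which C9' is the carbonyl carbon attached to ring B. Moving ring B from C9' to C3' makes the C3a'–C3' bond, and C6' maps onto the flavanone 7-position, where a chlorine can be carried as a coupling handle.

## Retrosynthetic reasoning

**End game (27 from 26 from 25).** No skeletal bond is cut. The two phenols of 27 are unmasked last from the benzyl ethers of 26 by hydrogenolysis, and the C9 hydroxyl before that from the silyl ether of 25. Benzyl is chosen for the phenols because aryl benzyl ethers cleave much faster than the two cyclic benzylic C–O bonds. Only the C9 hydroxyl is silylated, because only it interferes with a later step (hydroboration). The C9' hydroxyl stays free.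

**C7–C6' (25 from 23 and 15).** This is the only bond between the two stereochemical groups, so cutting it gives two halves of similar size, each with its own stereocentres. Forward, the exocyclic alkene of 23 is hydroborated to borane 24, which must place hydrogen on C4 trans to the C3 arm. A B-alkyl Suzuki coupling then joins C7 to the aryl chloride of 15. C4 is thus set in the same operation that joins the halves, and the chlorine is inert to everything before it.

**Adjustments on the dihydrobenzofuran (15 from 14 from 13 from 12).** The C9' alcohol comes from the ester of 12. The ring C tosylate, needed earlier as a deactivating group, is exchanged for benzyl. An aryl sulfonate could compete with the chloride in oxidative addition and could not be removed from the finished molecule without hot base.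

**Key disconnection (12 from 10).** The C3a'–C3' bond is cut and ring B is re-attached to C9', which becomes a ketone carbon; this is flavanone 10. The crowded aryl–C(sp3) bond and the C3' stereocentre are exchanged for an aryl ketone that comes with an acetophenone, and the stereochemical problem shrinks to one centre, C2'. The forward reaction, an oxidative 1,2-aryl shift, must move ring B and not ring C, and must leave the ester trans to ring C.

**Ring C to C2' (10 from 6 and 9).** The bond between C2' and ring C is cut. An enantioselective conjugate addition of boronic acid 9 to chromone 6 sets C2', the only centre in this half that needs a chiral catalyst. Cutting O1'–C2' instead (oxa-Michael closure of a chalcone) gives weaker enantiocontrol and is kept as a fallback.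

**Chromone and boronic acid (6 from 4 from 3 from 1; 9 from 8 from 7).** Chromone 6 comes from o-hydroxyacetophenone 4 by a one-carbon condensation, 4 from 3 by chelation-controlled mono-demethylation, and 3 from 1 by lithiation between the two methoxy groups (through 2). This fixes the 1,2,3,5-pattern of ring B from a symmetric commercial arene and puts the chlorine para to the acetyl group, where it ends as C6'. Boronic acid 9 comes from commercial boronate phenol 7 through 8.

**C3–C4 (23 from 22 from 21).** The tetrahydrofuran is opened at C3–C4. A radical generated at C3 from epoxide 21 cyclises 5-exo-dig onto the propargyl ether. This forms C3–C4, the exocyclic methylene and the C9 hydroxyl at once, with C3 trans to C2.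

**C2 (21 from 20 from 19 from 18 from 17 from 16).** Epoxidation (the oxirane carbon becomes a planar radical, so its configuration is irrelevant) and O-propargylation lead back to allylic alcohol 19. Its configuration comes from an enzymatic kinetic resolution of racemate 17, made from aldehyde 16. The resolution is placed at the second step of this branch, on its cheapest material.

## Alternatives that were turned down

**Alternative 1:** Ring B itself is taken apart. Cyclobutenone A1 (carrying the tetrahydrofuranylmethyl arm) and siloxyalkyne A2 (carrying C3', C9', C2' and ring C) are heated together. Ring opening to a vinylketene, [2+2] addition, a second ring opening and 6π closure form C7a'–C3a' and C4'–C5' and give resorcinol mono-silyl ether A3.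

- For: the substitution pattern of ring B is fixed by the mechanism. The two ring oxygens come out differentiated (free OH at C7a', silyl ether at C4'). The two halves are joined as the ring forms.
- Against: after the key step the dihydrofuran is still open. O1'–C2' must be closed by displacement at the benzylic C2', whose trans outcome rests on equilibration there. The C3' centre is propargylic in A2 and must survive heating. A1 and A2 each need long sequences. Desilylation, methylation and three debenzylations follow.
- Comparison: it is stronger on convergence and has no regiochemical question on ring B. The chosen route buys ring B as 1 instead, forms C3a'–C3' and sets C3' in one operation from flavanone 10, and is shorter overall.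

**Alternative 2:** The tetrahydrofuran is made by cutting C3–C4 and a temporary C7–C9 bond. Bis-allylic ether A4 (vinylboronate arm on the C2 carbinol, cinnamyl-type arm carrying the finished dihydrobenzofuran) undergoes a triplet-sensitised intramolecular [2+2] photocycloaddition to bicyclic boronate A5. Oxidation of C–B, β-scission of the cyclobutanol C7–C9 bond to a benzylic radical and an aldehyde, and reduction would follow.

- For: the 3,4-cis relation is locked by the cis ring fusion. This is firmer than the facial preference of a hydroboration, and on this point the alternative is stronger. The conditions are mild.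
- Against: it solves the easier half. The dihydrobenzofuran, with its crowded C3a'–C3' bond, must still be made first and then vinylated at C6'. Control of the 2,3-relation by C2 in the cycloaddition is uncertain. The fragmentation adds several steps, and the transient C9 aldehyde is α to C3 and could epimerise.
- Comparison: the chosen route spends its key step on the harder half and sets C4 in the coupling step, which costs no extra operation.

**Alternative 3:** O1'–C7a' and C3a'–C3' are cut together. An aryne is generated with fluoride from silyl triflate A6 (ring B with the whole tetrahydrofuran arm). The alkoxide of epoxy alcohol A7 adds at the aryne carbon remote from OMe, and the aryl anion then opens the epoxide at C3' (5-exo, with inversion) to give A8, one hydrogenolysis from 27.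

- For: this has the highest convergence, with the key step next to last. Both dihydrobenzofuran centres come from an epoxy alcohol of defined configuration. The regiochemistry of addition to a 3-alkoxyaryne is well understood. On convergence and on steps after the key step it is stronger.
- Against: an aryl anion formed by alkoxide addition to an aryne is normally protonated faster than it opens an unactivated epoxide. Under base A7 can undergo epoxide migration, which changes the oxygen that adds. A6 is a pentasubstituted arene made over many steps and consumed in an unprecedented step at the very end.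
- Comparison: the chosen route has class precedent for its key step, places the risk early on cheap material, and derives both dihydrobenzofuran centres from one catalytic enantioselective step.

Key step: step 7

Assumption: the R antipode of the pyridine–oxazoline ligand is taken to give the 2S flavanone 10, by analogy with the facial preference of this catalyst on cyclic enones; the other antipode is used if a first sample proves to be 2R.
Assumption: the lipase in step 12 is taken to acylate the R enantiomer of 17 (aryl as the large group, vinyl as the medium group).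

## Route

Step 1
Reactants: 1 1-chloro-3,5-dimethoxybenzene
Product: 3 1-(4-chloro-2,6-dimethoxyphenyl)ethan-1-one, via (4-chloro-2,6-dimethoxyphenyl)lithium 2 (not isolated)
Conditions: n-BuLi, THF, −20→0 °C; then MeC(O)N(OMe)Me, −78 °C→rt; 1 M HCl
Reagents that add atoms: N-methoxy-N-methylacetamide, CC(=O)N(C)OC
Why: Directed ortho-lithiation takes the proton between the two methoxy groups, and aryllithium 2 has chlorine meta to lithium, so it cannot lose LiCl to an aryne. Acylation with the Weinreb amide stops at the ketone (Weinreb ketone synthesis).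

Step 2
Reactants: 3 1-(4-chloro-2,6-dimethoxyphenyl)ethan-1-one
Product: 4 1-(4-chloro-2-hydroxy-6-methoxyphenyl)ethan-1-one
Conditions: BCl3, CH2Cl2, −78→0 °C; then H2O
Reagents that add atoms: none
Why: BCl3 binds the carbonyl oxygen and cleaves one flanking methyl ether. The six-membered boron chelate that results resists a second cleavage, so mono-demethylation is expected.

Step 3
Reactants: 4 1-(4-chloro-2-hydroxy-6-methoxyphenyl)ethan-1-one
Product: 6 7-chloro-5-methoxy-4H-chromen-4-one, via enaminone 5 (not isolated)
Conditions: Me2NCH(OMe)2, toluene, 100 °C; then conc. HCl, CH2Cl2, 40 °C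
Reagents that add atoms: N,N-dimethylformamide dimethyl acetal, COC(OC)N(C)C
Why: The acetyl methyl group condenses with the amide acetal to enaminone 5. Acid then drives addition of the phenol and loss of dimethylamine, the standard chromone synthesis from o-hydroxyacetophenones.

Step 4
Reactants: 7 2-methoxy-4-(4,4,5,5-tetramethyl-1,3,2-dioxaborolan-2-yl)phenol
Product: 8 2-methoxy-4-(4,4,5,5-tetramethyl-1,3,2-dioxaborolan-2-yl)phenyl 4-methylbenzenesulfonate
Conditions: TsCl, Et3N, DMAP (cat.), CH2Cl2, 0 °C→rt
Reagents that add atoms: 4-methylbenzenesulfonyl chloride, Cc1ccc(cc1)S(Cl)(=O)=O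
Why: Sulfonylation of the phenol; the pinacol boronate is inert to amine base and sulfonyl chloride.

Step 5
Reactants: 8 2-methoxy-4-(4,4,5,5-tetramethyl-1,3,2-dioxaborolan-2-yl)phenyl 4-methylbenzenesulfonate
Product: 9 [3-methoxy-4-(tosyloxy)phenyl]boronic acid
Conditions: NaIO4, NH4OAc, acetone/H2O, rt
Reagents that add atoms: water, O
Why: Periodate cleaves the pinacol released in the hydrolysis equilibrium of the boronate and so drives it to the free boronic acid. The near-neutral conditions leave the aryl tosylate intact.

Step 6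
Reactants: 6 7-chloro-5-methoxy-4H-chromen-4-one; 9 [3-methoxy-4-(tosyloxy)phenyl]boronic acid
Product: 10 (2S)-7-chloro-5-methoxy-2-[3-methoxy-4-(tosyloxy)phenyl]-2,3-dihydro-4H-chromen-4-one
Conditions: Pd(OCOCF3)2 (5 mol%), (R)-4-tert-butyl-2-(pyridin-2-yl)-4,5-dihydrooxazole (6 mol%), NH4PF6, H2O, ClCH2CH2Cl, 60 °C
Reagents that add atoms: none
Why: Enantioselective conjugate addition of an arylboronic acid to a chromone under cationic divalent palladium: transmetalation, face-selective insertion of the chromone C=C bond into the Pd–aryl bond, then protonolysis of the palladium enolate. The tert-butyl group of the ligand blocks one face and so sets C2' (S). No zerovalent palladium is involved, so the aryl chloride and tosylate survive, and the near-neutral medium avoids retro-oxa-Michael opening of the flavanone.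

Step 7
Reactants: 10 (2S)-7-chloro-5-methoxy-2-[3-methoxy-4-(tosyloxy)phenyl]-2,3-dihydro-4H-chromen-4-one
Product: 12 methyl (2S,3S)-6-chloro-4-methoxy-2-[3-methoxy-4-(tosyloxy)phenyl]-2,3-dihydro-1-benzofuran-3-carboxylate, via enol ether 11 (not isolated)
Conditions: PhI(OAc)2, conc. H2SO4, HC(OMe)3, rt
Reagents that add atoms: trimethyl orthoformate, COC(OC)OC
Why: Acid and the orthoformate turn ketone 10 into enol ether 11, whose C3' is attacked by the acid-activated trivalent iodine reagent trans to ring C while methanol caps the oxocarbenium at C9' (the old carbonyl carbon). With the iodanyl group pseudo-equatorial and antiperiplanar to the C9'–C3a' bond, iodobenzene leaves as ring B shifts from C9' to C3' through a bridged phenonium transition state, and the dimethoxycarbenium ion left at C9' collapses to the methyl ester. The closest known reactions are the ring contraction of flavanones to methyl trans-2-aryl-2,3-dihydrobenzofuran-3-carboxylates with PhI(OAc)2 or Tl(NO3)3 and the related conversion of aryl methyl ketones into methyl arylacetates. The dihydrofuran ring is closed by contraction of the pyranone, not by a cyclisation: C3a'–C3' forms as C3a'–C9' breaks (a 1,2-shift through a three-membered bridged array) and C9' is pushed out of the ring. C3' is controlled by C2': attack trans to ring C followed by migration with inversion at C3' leads directly to the trans ester, and because C3' is benzylic and α to the ester any cis isomer can be equilibrated to trans (acid in the flask, or catalytic NaOMe afterwards) without touching C2'. The step needs ring B to migrate in preference to ring C (which would give an isoflavone), to loss of the C2' hydrogen (flavone) and to substitution by methanol at C3'. Ring B is favoured because the migrating carbon C3a' has oxygen on both ortho carbons (C7a' and C4'), which stabilise the phenonium ion, while the sulfonate deactivates ring C and also disfavours ionisation at C2'.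

Step 8
Reactants: 12 methyl (2S,3S)-6-chloro-4-methoxy-2-[3-methoxy-4-(tosyloxy)phenyl]-2,3-dihydro-1-benzofuran-3-carboxylate
Product: 13 {(2S,3R)-6-chloro-4-methoxy-2-[3-methoxy-4-(tosyloxy)phenyl]-2,3-dihydro-1-benzofuran-3-yl}methanol
Conditions: LiBH4, THF/MeOH, 0 °C→rt
Reagents that add atoms: none
Why: Chemoselective ester reduction; LiBH4 leaves the aryl sulfonate and aryl chloride alone, and without base the C3' centre is not enolised. The change of descriptor at C3' (S to R) is a change of priorities only.

Step 9
Reactants: 13 {(2S,3R)-6-chloro-4-methoxy-2-[3-methoxy-4-(tosyloxy)phenyl]-2,3-dihydro-1-benzofuran-3-yl}methanol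
Product: 14 4-[(2S,3R)-6-chloro-3-(hydroxymethyl)-4-methoxy-2,3-dihydro-1-benzofuran-2-yl]-2-methoxyphenol
Conditions: KOH, MeOH/THF/H2O, 60 °C; then 1 M HCl to pH 6
Reagents that add atoms: none
Why: Hydroxide attacks sulfur of the aryl sulfonate and frees the phenolate. At 60 °C the phenylcoumaran is well below the range of phenolate-driven ring opening, and neither stereocentre carries an acidic hydrogen.

Step 10
Reactants: 14 4-[(2S,3R)-6-chloro-3-(hydroxymethyl)-4-methoxy-2,3-dihydro-1-benzofuran-2-yl]-2-methoxyphenol
Product: 15 {(2S,3R)-2-[4-(benzyloxy)-3-methoxyphenyl]-6-chloro-4-methoxy-2,3-dihydro-1-benzofuran-3-yl}methanol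
Conditions: BnBr, K2CO3, acetone, 50 °C
Reagents that add atoms: benzyl bromide, BrCc1ccccc1
Why: Williamson etherification; carbonate deprotonates only the phenol, so the primary alcohol stays free.

Step 11
Reactants: 16 3-(benzyloxy)-4-methoxybenzaldehyde
Product: 17 rac-1-[3-(benzyloxy)-4-methoxyphenyl]prop-2-en-1-ol
Conditions: CH2=CHMgBr, THF, −78→0 °C; then H2O/aq. NH4Cl
Reagents that add atoms: vinylmagnesium bromide, C=C[Mg]Br
Why: Grignard addition to the aldehyde gives the racemic allylic alcohol.

Step 12
Reactants: 17 rac-1-[3-(benzyloxy)-4-methoxyphenyl]prop-2-en-1-ol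
Product: 18 (1R)-1-[3-(benzyloxy)-4-methoxyphenyl]prop-2-en-1-yl acetate
Conditions: Candida antarctica lipase B (immobilised), vinyl acetate, MTBE, 30 °C, stopped near half conversion
Reagents that add atoms: vinyl acetate, CC(=O)OC=C
Why: Lipase-catalysed kinetic resolution by irreversible transesterification: the enzyme acylates the enantiomer with aryl as large and vinyl as medium group (R), which fixes the future C2 configuration. The unreacted S enantiomer of 17 is removed by chromatography.

Step 13
Reactants: 18 (1R)-1-[3-(benzyloxy)-4-methoxyphenyl]prop-2-en-1-yl acetate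
Product: 19 (1R)-1-[3-(benzyloxy)-4-methoxyphenyl]prop-2-en-1-ol
Conditions: K2CO3 (cat.), MeOH, 0 °C
Reagents that add atoms: none
Why: Base-catalysed transesterification by acyl–oxygen cleavage, so the stereocentre is not touched. Base and low temperature keep the ionisation-prone benzylic allylic C–O bond intact.

Step 14
Reactants: 19 (1R)-1-[3-(benzyloxy)-4-methoxyphenyl]prop-2-en-1-ol
Product: 20 2-(benzyloxy)-1-methoxy-4-[(1R)-1-(prop-2-yn-1-yloxy)prop-2-en-1-yl]benzene
Conditions: NaH, propargyl bromide, THF/DMF, 0 °C→rt
Reagents that add atoms: propargyl bromide, C#CCBr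
Why: Williamson etherification of the alkoxide; the C–O bond of the stereocentre is not involved, so configuration is retained.

Step 15
Reactants: 20 2-(benzyloxy)-1-methoxy-4-[(1R)-1-(prop-2-yn-1-yloxy)prop-2-en-1-yl]benzene
Product: 21 2-{(S)-[3-(benzyloxy)-4-methoxyphenyl](prop-2-yn-1-yloxy)methyl}oxirane (both epimers at the oxirane carbon)
Conditions: mCPBA, NaHCO3, CH2Cl2, 0 °C→rt
Reagents that add atoms: 3-chloroperoxybenzoic acid, OOC(=O)c1cccc(Cl)c1
Why: Prilezhaev epoxidation of the only alkene; the alkyne and the arene are much less reactive towards the peracid. Both epimers are carried on because the oxirane carbon becomes a planar radical in the next step (the S descriptor at the benzylic carbon is a change of priorities only).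

Step 16
Reactants: 21 2-{(S)-[3-(benzyloxy)-4-methoxyphenyl](prop-2-yn-1-yloxy)methyl}oxirane
Product: 22 {(2R,3S)-2-[3-(benzyloxy)-4-methoxyphenyl]-4-methylideneoxolan-3-yl}methanol
Conditions: Cp2TiCl2, Zn dust, THF, rt (21 added slowly to the preformed Cp2TiCl); then aq. NaH2PO4
Reagents that add atoms: none
Why: Single-electron opening of the epoxide by Cp2TiCl (trivalent titanium) gives the secondary β-titanoxy radical at C3, which cyclises 5-exo-dig onto the alkyne to form C3–C4; the vinyl radical is quenched by hydrogen abstraction from THF or by a second Cp2TiCl and protonolysis. C3 is set trans to C2 because ring A and the CH2OTi arm both sit pseudo-equatorial in the chair-like transition state.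

Step 17
Reactants: 22 {(2R,3S)-2-[3-(benzyloxy)-4-methoxyphenyl]-4-methylideneoxolan-3-yl}methanol
Product: 23 ({(2R,3S)-2-[3-(benzyloxy)-4-methoxyphenyl]-4-methylideneoxolan-3-yl}methoxy)(tert-butyl)dimethylsilane
Conditions: TBSCl, imidazole, DMF, rt
Reagents that add atoms: tert-butyldimethylsilyl chloride, CC(C)(C)[Si](C)(C)Cl
Why: Standard silylation of the primary alcohol, so that the borane is not consumed and the C3 arm becomes the larger group next to the alkene.

Step 18
Reactants: 23 ({(2R,3S)-2-[3-(benzyloxy)-4-methoxyphenyl]-4-methylideneoxolan-3-yl}methoxy)(tert-butyl)dimethylsilane; 15 {(2S,3R)-2-[4-(benzyloxy)-3-methoxyphenyl]-6-chloro-4-methoxy-2,3-dihydro-1-benzofuran-3-yl}methanol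
Product: 25 [(2S,3R)-2-[4-(benzyloxy)-3-methoxyphenyl]-6-{[(3S,4S,5R)-5-[3-(benzyloxy)-4-methoxyphenyl]-4-({[tert-butyl(dimethyl)silyl]oxy}methyl)oxolan-3-yl]methyl}-4-methoxy-2,3-dihydro-1-benzofuran-3-yl]methanol, via B-alkyl-9-BBN adduct 24 (not isolated)
Conditions: 9-BBN-H, THF, 0 °C→rt; then 15, Pd(OAc)2 (5 mol%), SPhos (10 mol%), K3PO4 (3 M aq.), THF, 65 °C
Reagents that add atoms: none
Why: Hydroboration places boron on the terminal carbon and hydrogen on C4 from the face opposite the adjacent C3 silyloxymethyl arm, so C7 ends cis to C9 (4S). The B-alkyl Suzuki–Miyaura coupling then joins C7 to C6': the electron-rich biaryl phosphine enables oxidative addition of the aryl chloride, and aqueous K3PO4 forms the borate for transmetalation, which does not involve C4. The benzyl ethers, the silyl ether and the free C9' alcohol are inert.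

Step 19
Reactants: 25 [(2S,3R)-2-[4-(benzyloxy)-3-methoxyphenyl]-6-{[(3S,4S,5R)-5-[3-(benzyloxy)-4-methoxyphenyl]-4-({[tert-butyl(dimethyl)silyl]oxy}methyl)oxolan-3-yl]methyl}-4-methoxy-2,3-dihydro-1-benzofuran-3-yl]methanol
Product: 26 [(2S,3R)-2-[4-(benzyloxy)-3-methoxyphenyl]-6-{[(3S,4S,5R)-5-[3-(benzyloxy)-4-methoxyphenyl]-4-(hydroxymethyl)oxolan-3-yl]methyl}-4-methoxy-2,3-dihydro-1-benzofuran-3-yl]methanol
Conditions: tetrabutylammonium fluoride, THF, 0 °C→rt
Reagents that add atoms: none
Why: Fluoride cleaves the Si–O bond; nothing else in 25 responds.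

Step 20
Reactants: 26 [(2S,3R)-2-[4-(benzyloxy)-3-methoxyphenyl]-6-{[(3S,4S,5R)-5-[3-(benzyloxy)-4-methoxyphenyl]-4-(hydroxymethyl)oxolan-3-yl]methyl}-4-methoxy-2,3-dihydro-1-benzofuran-3-yl]methanol
Product: 27 4-[(2S,3R)-3-(hydroxymethyl)-6-{[(3S,4S,5R)-5-(3-hydroxy-4-methoxyphenyl)-4-(hydroxymethyl)oxolan-3-yl]methyl}-4-methoxy-2,3-dihydro-1-benzofuran-2-yl]-2-methoxyphenol
Conditions: H2 (1 atm), Pd/C (10%), EtOAc, rt, stopped once both benzyl groups are gone
Reagents that add atoms: none
Why: Hydrogenolysis of the two aryl benzyl ethers; these cleave far faster than the cyclic benzylic ethers C2–O1 and C2'–O1', so the neutral, short reaction should leave both rings and all five stereocentres intact.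

## Compound list

1 | 1-chloro-3,5-dimethoxybenzene | COc1cc(Cl)cc(OC)c1 | starting material
2 | (4-chloro-2,6-dimethoxyphenyl)lithium | [Li]c1c(OC)cc(Cl)cc1OC | intermediate
3 | 1-(4-chloro-2,6-dimethoxyphenyl)ethan-1-one | CC(=O)c1c(OC)cc(Cl)cc1OC | intermediate
4 | 1-(4-chloro-2-hydroxy-6-methoxyphenyl)ethan-1-one | CC(=O)c1c(O)cc(Cl)cc1OC | intermediate
5 | (E)-1-(4-chloro-2-hydroxy-6-methoxyphenyl)-3-(dimethylamino)prop-2-en-1-one | CN(C)/C=C/C(=O)c1c(O)cc(Cl)cc1OC | intermediate
6 | 7-chloro-5-methoxy-4H-chromen-4-one | COc1cc(Cl)cc2occc(=O)c12 | intermediate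
7 | 2-methoxy-4-(4,4,5,5-tetramethyl-1,3,2-dioxaborolan-2-yl)phenol | COc1cc(B2OC(C)(C)C(C)(C)O2)ccc1O | starting material
8 | 2-methoxy-4-(4,4,5,5-tetramethyl-1,3,2-dioxaborolan-2-yl)phenyl 4-methylbenzenesulfonate | COc1cc(B2OC(C)(C)C(C)(C)O2)ccc1OS(=O)(=O)c1ccc(C)cc1 | intermediate
9 | [3-methoxy-4-(tosyloxy)phenyl]boronic acid | COc1cc(B(O)O)ccc1OS(=O)(=O)c1ccc(C)cc1 | intermediate
10 | (2S)-7-chloro-5-methoxy-2-[3-methoxy-4-(tosyloxy)phenyl]-2,3-dihydro-4H-chromen-4-one | Clc1cc(OC)c2c(c1)O[C@H](c1ccc(OS(=O)(=O)c3ccc(C)cc3)c(OC)c1)CC2=O | intermediate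
11 | (2S)-7-chloro-4,5-dimethoxy-2-[3-methoxy-4-(tosyloxy)phenyl]-2H-chromene | Clc1cc(OC)c2c(c1)O[C@H](c1ccc(OS(=O)(=O)c3ccc(C)cc3)c(OC)c1)C=C2OC | intermediate
12 | methyl (2S,3S)-6-chloro-4-methoxy-2-[3-methoxy-4-(tosyloxy)phenyl]-2,3-dihydro-1-benzofuran-3-carboxylate (trans) | Clc1cc(OC)c2c(c1)O[C@H](c1ccc(OS(=O)(=O)c3ccc(C)cc3)c(OC)c1)[C@H]2C(=O)OC | intermediate
13 | {(2S,3R)-6-chloro-4-methoxy-2-[3-methoxy-4-(tosyloxy)phenyl]-2,3-dihydro-1-benzofuran-3-yl}methanol | Clc1cc(OC)c2c(c1)O[C@H](c1ccc(OS(=O)(=O)c3ccc(C)cc3)c(OC)c1)[C@H]2CO | intermediate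
14 | 4-[(2S,3R)-6-chloro-3-(hydroxymethyl)-4-methoxy-2,3-dihydro-1-benzofuran-2-yl]-2-methoxyphenol | Clc1cc(OC)c2c(c1)O[C@H](c1ccc(O)c(OC)c1)[C@H]2CO | intermediate
15 | {(2S,3R)-2-[4-(benzyloxy)-3-methoxyphenyl]-6-chloro-4-methoxy-2,3-dihydro-1-benzofuran-3-yl}methanol | Clc1cc(OC)c2c(c1)O[C@H](c1ccc(OCc3ccccc3)c(OC)c1)[C@H]2CO | intermediate
16 | 3-(benzyloxy)-4-methoxybenzaldehyde | COc1ccc(C=O)cc1OCc1ccccc1 | starting material
17 | rac-1-[3-(benzyloxy)-4-methoxyphenyl]prop-2-en-1-ol | COc1ccc(C(O)C=C)cc1OCc1ccccc1 | intermediate
18 | (1R)-1-[3-(benzyloxy)-4-methoxyphenyl]prop-2-en-1-yl acetate | COc1ccc([C@@H](C=C)OC(C)=O)cc1OCc1ccccc1 | intermediate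
19 | (1R)-1-[3-(benzyloxy)-4-methoxyphenyl]prop-2-en-1-ol | COc1ccc([C@@H](C=C)O)cc1OCc1ccccc1 | intermediate
20 | 2-(benzyloxy)-1-methoxy-4-[(1R)-1-(prop-2-yn-1-yloxy)prop-2-en-1-yl]benzene | COc1ccc([C@@H](C=C)OCC#C)cc1OCc1ccccc1 | intermediate
21 | 2-{(S)-[3-(benzyloxy)-4-methoxyphenyl](prop-2-yn-1-yloxy)methyl}oxirane (both epimers at the oxirane carbon) | COc1ccc([C@@H](C2CO2)OCC#C)cc1OCc1ccccc1 | intermediate
22 | {(2R,3S)-2-[3-(benzyloxy)-4-methoxyphenyl]-4-methylideneoxolan-3-yl}methanol | COc1ccc([C@@H]2OCC(=C)[C@H]2CO)cc1OCc1ccccc1 | intermediate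
23 | ({(2R,3S)-2-[3-(benzyloxy)-4-methoxyphenyl]-4-methylideneoxolan-3-yl}methoxy)(tert-butyl)dimethylsilane | COc1ccc([C@@H]2OCC(=C)[C@H]2CO[Si](C)(C)C(C)(C)C)cc1OCc1ccccc1 | intermediate
24 | 9-{[(3S,4S,5R)-5-[3-(benzyloxy)-4-methoxyphenyl]-4-({[tert-butyl(dimethyl)silyl]oxy}methyl)oxolan-3-yl]methyl}-9-borabicyclo[3.3.1]nonane | COc1ccc([C@@H]2OC[C@@H](CB3C4CCCC3CCC4)[C@H]2CO[Si](C)(C)C(C)(C)C)cc1OCc1ccccc1 | intermediate
25 | [(2S,3R)-2-[4-(benzyloxy)-3-methoxyphenyl]-6-{[(3S,4S,5R)-5-[3-(benzyloxy)-4-methoxyphenyl]-4-({[tert-butyl(dimethyl)silyl]oxy}methyl)oxolan-3-yl]methyl}-4-methoxy-2,3-dihydro-1-benzofuran-3-yl]methanol | COc1ccc([C@@H]2OC[C@@H](Cc3cc(OC)c4c(c3)O[C@H](c3ccc(OCc5ccccc5)c(OC)c3)[C@H]4CO)[C@H]2CO[Si](C)(C)C(C)(C)C)cc1OCc1ccccc1 | intermediate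
26 | [(2S,3R)-2-[4-(benzyloxy)-3-methoxyphenyl]-6-{[(3S,4S,5R)-5-[3-(benzyloxy)-4-methoxyphenyl]-4-(hydroxymethyl)oxolan-3-yl]methyl}-4-methoxy-2,3-dihydro-1-benzofuran-3-yl]methanol | COc1ccc([C@@H]2OC[C@@H](Cc3cc(OC)c4c(c3)O[C@H](c3ccc(OCc5ccccc5)c(OC)c3)[C@H]4CO)[C@H]2CO)cc1OCc1ccccc1 | intermediate
27 | 4-[(2S,3R)-3-(hydroxymethyl)-6-{[(3S,4S,5R)-5-(3-hydroxy-4-methoxyphenyl)-4-(hydroxymethyl)oxolan-3-yl]methyl}-4-methoxy-2,3-dihydro-1-benzofuran-2-yl]-2-methoxyphenol | COc1ccc([C@@H]2OC[C@@H](Cc3cc(OC)c4c(c3)O[C@H](c3ccc(O)c(OC)c3)[C@H]4CO)[C@H]2CO)cc1O | target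

## Step count and risks

Total step count: 20. Longest linear sequence: 11 steps (steps 1, 2, 3, 6, 7, 8, 9, 10, 18, 19, 20). The boronic acid branch (steps 4, 5) joins at step 6 and the tetrahydrofuran branch (steps 11 to 17) at step 18.

Steps least certain to work:

**Step 7 (key step).** Three things may go wrong: migration of ring C in place of ring B, or loss of the C2' hydrogen, may compete; the electron-rich ring B may be attacked on carbon by the iodine reagent; and enol ether formation may be slow because the ketone is flanked by the 5-methoxy group. The fallback sets out from 10 and returns at 12, and reaches the same ring contraction through a carbene instead of an oxidation.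
- Flavanone 10 is converted by detrifluoroacetylative diazo transfer (LiN(SiMe3)2, THF, −78 °C; CF3CO2CH2CF3; then MsN3, Et3N, aqueous MeCN) into (2R)-7-chloro-3-diazo-5-methoxy-2-[3-methoxy-4-(tosyloxy)phenyl]-2,3-dihydro-4H-chromen-4-one F1. The R descriptor reflects a change of priorities; C2' keeps its spatial arrangement. The low temperature is meant to keep the enolate from expelling the phenoxide.
- Irradiation of F1 in MeOH (350 nm) should bring about a Wolff rearrangement. The diazo ketone is held s-cis by the ring and loses nitrogen as ring B migrates from C9' to C3'; methanol adds to the ketene.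
- Brief treatment of the resulting cis/trans ester mixture with catalytic NaOMe in MeOH should give 12.

**Step 6.** Insertion into the electron-rich 5-methoxychromone may be slow, so that protodeboronation of 9 takes over, and facial discrimination may be incomplete. The fallback sets out from 4 and returns at 10.
- Vanillin is tosylated (TsCl, Et3N, CH2Cl2) to 4-formyl-2-methoxyphenyl 4-methylbenzenesulfonate F2.
- Condensation of 4 with F2 (pyrrolidine, EtOH, reflux) should give (E)-1-(4-chloro-2-hydroxy-6-methoxyphenyl)-3-[3-methoxy-4-(tosyloxy)phenyl]prop-2-en-1-one F3. This closes under the same conditions by oxa-Michael addition to the racemic flavanone rac-7-chloro-5-methoxy-2-[3-methoxy-4-(tosyloxy)phenyl]-2,3-dihydro-4H-chromen-4-one F4.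
- A kinetic resolution by Noyori asymmetric transfer hydrogenation (RuCl[(R,R)-TsDPEN](p-cymene), HCO2H/Et3N, EtOAc, rt, stopped near half conversion) should reduce the 2R enantiomer to (2R,4R)-7-chloro-5-methoxy-2-[3-methoxy-4-(tosyloxy)phenyl]-3,4-dihydro-2H-chromen-4-ol F5 and leave 10, which is separated by chromatography.

**Step 16.** The radical may be intercepted by a second Cp2TiCl before it cyclises (deoxygenation back to the alkene), and the trans preference at C3 may be incomplete. The fallback sets out from 20 and returns at 22; it forms the same C3–C4 bond without the epoxide or a radical.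
- Enyne 20 undergoes a palladium-catalysed borylative cyclisation (Pd(OAc)2, bis(pinacolato)diboron, MeOH, toluene, 50 °C): hydropalladation of the alkyne, 5-exo carbopalladation of the vinyl group and C–B bond formation. This should give 2-({(2R,3R)-2-[3-(benzyloxy)-4-methoxyphenyl]-4-methylideneoxolan-3-yl}methyl)-4,4,5,5-tetramethyl-1,3,2-dioxaborolane F6 (same spatial arrangement at C3 as in 22).
- Oxidation of F6 (NaBO3·4H2O, THF/H2O, rt) gives 22.

**Step 18.** Oxidative addition of the electron-rich aryl chloride may be slow, so that protodeboronation or β-hydride elimination of the alkyl group takes over, and hydroboration may show incomplete facial selectivity at C4. The fallback sets out from 23 and returns at 25; it changes the carbon nucleophile and allows the C4 epimers to be separated before coupling.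
- Alkene 23 is hydroborated and oxidised (9-BBN-H, THF; then NaBO3·4H2O) to {(3R,4S,5R)-5-[3-(benzyloxy)-4-methoxyphenyl]-4-({[tert-butyl(dimethyl)silyl]oxy}methyl)oxolan-3-yl}methanol F7, which is purified from any C4 epimer.
- Iodination (I2, PPh3, imidazole, CH2Cl2) gives tert-butyl({(2R,3S,4S)-2-[3-(benzyloxy)-4-methoxyphenyl]-4-(iodomethyl)oxolan-3-yl}methoxy)dimethylsilane F8.
- Zinc insertion (Zn dust, LiCl, THF) gives ({(3S,4S,5R)-5-[3-(benzyloxy)-4-methoxyphenyl]-4-({[tert-butyl(dimethyl)silyl]oxy}methyl)oxolan-3-yl}methyl)(iodo)zinc F9.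
- A Negishi coupling of F9 (in excess) with 15 (Pd(OAc)2, SPhos, THF, rt→50 °C) needs no base, tolerates the free alcohol and should give 25.

## Further compounds

F1 | step 7 | (2R)-7-chloro-3-diazo-5-methoxy-2-[3-methoxy-4-(tosyloxy)phenyl]-2,3-dihydro-4H-chromen-4-one | Clc1cc(OC)c2c(c1)O[C@H](c1ccc(OS(=O)(=O)c3ccc(C)cc3)c(OC)c1)C(=[N+]=[N-])C2=O
F2 | step 6 | 4-formyl-2-methoxyphenyl 4-methylbenzenesulfonate | COc1cc(C=O)ccc1OS(=O)(=O)c1ccc(C)cc1
F3 | step 6 | (E)-1-(4-chloro-2-hydroxy-6-methoxyphenyl)-3-[3-methoxy-4-(tosyloxy)phenyl]prop-2-en-1-one | COc1cc(Cl)cc(O)c1C(=O)/C=C/c1ccc(OS(=O)(=O)c2ccc(C)cc2)c(OC)c1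
F4 | step 6 | rac-7-chloro-5-methoxy-2-[3-methoxy-4-(tosyloxy)phenyl]-2,3-dihydro-4H-chromen-4-one | Clc1cc(OC)c2c(c1)OC(c1ccc(OS(=O)(=O)c3ccc(C)cc3)c(OC)c1)CC2=O
F5 | step 6 | (2R,4R)-7-chloro-5-methoxy-2-[3-methoxy-4-(tosyloxy)phenyl]-3,4-dihydro-2H-chromen-4-ol | Clc1cc(OC)c2c(c1)O[C@@H](c1ccc(OS(=O)(=O)c3ccc(C)cc3)c(OC)c1)C[C@H]2O
F6 | step 16 | 2-({(2R,3R)-2-[3-(benzyloxy)-4-methoxyphenyl]-4-methylideneoxolan-3-yl}methyl)-4,4,5,5-tetramethyl-1,3,2-dioxaborolane | COc1ccc([C@@H]2OCC(=C)[C@H]2CB2OC(C)(C)C(C)(C)O2)cc1OCc1ccccc1
F7 | step 18 | {(3R,4S,5R)-5-[3-(benzyloxy)-4-methoxyphenyl]-4-({[tert-butyl(dimethyl)silyl]oxy}methyl)oxolan-3-yl}methanol | COc1ccc([C@@H]2OC[C@@H](CO)[C@H]2CO[Si](C)(C)C(C)(C)C)cc1OCc1ccccc1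
F8 | step 18 | tert-butyl({(2R,3S,4S)-2-[3-(benzyloxy)-4-methoxyphenyl]-4-(iodomethyl)oxolan-3-yl}methoxy)dimethylsilane | COc1ccc([C@@H]2OC[C@@H](CI)[C@H]2CO[Si](C)(C)C(C)(C)C)cc1OCc1ccccc1
F9 | step 18 | ({(3S,4S,5R)-5-[3-(benzyloxy)-4-methoxyphenyl]-4-({[tert-butyl(dimethyl)silyl]oxy}methyl)oxolan-3-yl}methyl)(iodo)zinc | COc1ccc([C@@H]2OC[C@@H](C[Zn]I)[C@H]2CO[Si](C)(C)C(C)(C)C)cc1OCc1ccccc1
A1 | alternative 1 | 3-{[(3S,4S,5R)-5-[3-(benzyloxy)-4-methoxyphenyl]-4-[(benzyloxy)methyl]oxolan-3-yl]methyl}cyclobut-2-en-1-one | COc1ccc([C@@H]2OC[C@@H](CC3=CC(=O)C3)[C@H]2COCc2ccccc2)cc1OCc1ccccc1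
A2 | alternative 1 | {[(3R,4R)-4-[4-(benzyloxy)-3-methoxyphenyl]-3-[(benzyloxy)methyl]-4-{[tert-butyl(dimethyl)silyl]oxy}but-1-yn-1-yl]oxy}tri(propan-2-yl)silane | CC(C)[Si](C(C)C)(C(C)C)OC#C[C@H](COCc1ccccc1)[C@@H](O[Si](C)(C)C(C)(C)C)c1ccc(OCc2ccccc2)c(OC)c1
A3 | alternative 1 | 2,5-disubstituted resorcinol mono-triisopropylsilyl ether (ring B with both side chains, free OH at C7a', silyl ether at C4') | COc1ccc([C@@H]2OC[C@@H](Cc3cc(O[Si](C(C)C)(C(C)C)C(C)C)c([C@H](COCc4ccccc4)[C@@H](O[Si](C)(C)C(C)(C)C)c4ccc(OCc5ccccc5)c(OC)c4)c(O)c3)[C@H]2COCc2ccccc2)cc1OCc1ccccc1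
A4 | alternative 2 | bis-allylic ether of (1R)-1-[3-(benzyloxy)-4-methoxyphenyl]-3-(pinacolboryl)prop-2-en-1-ol with the (E)-3-arylallyl arm that carries the silyl-protected dihydrobenzofuran | COc1ccc([C@@H](/C=C/B2OC(C)(C)C(C)(C)O2)OC/C=C/c2cc(OC)c3c(c2)O[C@H](c2ccc(OCc4ccccc4)c(OC)c2)[C@H]3CO[Si](C)(C)C(C)(C)C)cc1OCc1ccccc1
A5 | alternative 2 | 3-oxabicyclo[3.2.0]heptane cyclobutylboronate (one C7/C9 isomer) | COc1ccc([C@@H]2OC[C@H]3[C@H](c4cc(OC)c5c(c4)O[C@H](c4ccc(OCc6ccccc6)c(OC)c4)[C@H]5CO[Si](C)(C)C(C)(C)C)[C@@H](B4OC(C)(C)C(C)(C)O4)[C@@H]23)cc1OCc1ccccc1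
A6 | alternative 3 | 5-{[(3S,4S,5R)-5-[3-(benzyloxy)-4-methoxyphenyl]-4-[(benzyloxy)methyl]oxolan-3-yl]methyl}-3-methoxy-2-(trimethylsilyl)phenyl trifluoromethanesulfonate | COc1ccc([C@@H]2OC[C@@H](Cc3cc(OC)c([Si](C)(C)C)c(OS(=O)(=O)C(F)(F)F)c3)[C@H]2COCc2ccccc2)cc1OCc1ccccc1
A7 | alternative 3 | (R)-[4-(benzyloxy)-3-methoxyphenyl][(2S)-oxiran-2-yl]methanol | O[C@H](c1ccc(OCc2ccccc2)c(OC)c1)[C@@H]1CO1
A8 | alternative 3 | tri-O-benzyl derivative of 27 with free C9' hydroxyl | COc1ccc([C@@H]2OC[C@@H](Cc3cc(OC)c4c(c3)O[C@H](c3ccc(OCc5ccccc5)c(OC)c3)[C@H]4CO)[C@H]2COCc2ccccc2)cc1OCc1ccccc1
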